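## Retrosynthetic overview

1. Plakortolide F ⇒ the 1,2-dioxane closes last, by intramolecular peroxy-Michael addition of a C6 tertiary hydroperoxide onto a butenolide (sets C3, cis-fused). The hydroperoxide ⇒ Mukaiyama–Isayama hydroperoxysilylation of the 1,1-disubstituted alkene 16.
2. Alkene 16 ⇒ C6 ketone 15 ⇒ 2,2-dialkyl-1,3-dithiane 14. The butenolide (first ring) ⇒ Z-olefination/lactonisation of the tertiary α-hydroxy aldehyde 12.
3. Key C5–C6 bond: C6, a carbonyl carbon, is made nucleophilic as a dithiane acyl anion and opens the epoxide CH2 of (R)-2-methylglycidol 6, in one pot, after the same carbon has been alkylated with bromide 4. C4 comes from the chiral pool.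
4. Bromide 4 ⇒ aryl Grignard reagent + 1,9-dibromononane.
5. Ring order: butenolide, then 1,2-dioxane. C6 (methyl versus n-alkyl on a radical centre) cannot be controlled; the unwanted C6 epimer is removed after the last step.

## Conventions and assumptions

Numbering used for the target: C1 lactone C=O, C2 CH2, C3 CH–OO, C4 C(Me)–O(lactone), C5 CH2, C6 C(Me)–OO, then the nonyl chain. The target is (3S,4S,6R). TBS = tert-butyldimethylsilyl.

Assumption: (R)-2-methylglycidol (sold as such and as its crystalline 4-nitrobenzoate) is used at ≥98% ee.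

Assumption: compounds 17 and 18 are the (6R) epimers. Their (6S) epimers, which step 7 forms in about equal amount, are referred to in words, travel with them through step 8 and are removed there.

## Route

Step 1
Reactants: 1 (4-bromophenoxy)(tert-butyl)dimethylsilane; 2 1,9-dibromononane (3 equiv)
Product: 4 [4-(9-bromononyl)phenoxy](tert-butyl)dimethylsilane, via arylmagnesium bromide 3 (not isolated)
Conditions: Mg, THF, reflux; then 2, Li2CuCl4 (3 mol %), THF–NMP, 0 °C → rt
Reagents that add atoms: none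
Why: Kochi–Cahiez copper-catalysed Grignard/alkyl bromide cross-coupling; the excess of the cheap dibromide suppresses double arylation and the aryl silyl ether is inert to the Grignard reagent.

Step 2
Reactants: 5 1,3-dithiane (1.05 equiv); 4 (1.0 equiv); 6 (R)-2-methylglycidol (1.5 equiv)
Product: 11 (2S)-3-[2-(9-{4-[(TBS)oxy]phenyl}nonyl)-1,3-dithian-2-yl]-2-methylpropane-1,2-diol, via 2-lithio-1,3-dithiane 7 (not isolated), via 2-alkyl-1,3-dithiane 8 (not isolated), via 2-lithio-2-alkyl-1,3-dithiane 9 (not isolated), via lithium alkoxide of the glycidol 10 (not isolated)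
Conditions: 5, n-BuLi (1.05 equiv), THF, −30 °C; 4, −78 → 0 °C; t-BuLi (1.1 equiv), THF–HMPA (10:1), −78 °C; then 10 (from 6 + n-BuLi, 1.5 equiv each, THF, −78 °C), −78 → 0 °C; H2O quench
Reagents that add atoms: none
Why: Corey–Seebach dithiane umpolung run as a one-pot linchpin coupling, in which the future C6 carbonyl carbon reacts twice as a carbanion, first in an SN2 alkylation with the primary bromide and then in an SN2 opening of the epoxide CH2 (future C5), so two carbons that are both natural acceptors are joined; the C4 stereocentre is taken over unchanged from 6 because no bond to it is made or broken and the Payne rearrangement of alkoxide 10 is degenerate (it returns the same enantiomer).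

Step 3
Reactants: 11
Product: 12 (2S)-2-hydroxy-2-methyl-3-[2-(9-{4-[(TBS)oxy]phenyl}nonyl)-1,3-dithian-2-yl]propanal
Conditions: SO3·pyridine, DMSO, Et3N, CH2Cl2, 0 °C; used crude
Reagents that add atoms: none
Why: Parikh–Doering oxidation takes only the primary alcohol (the tertiary one cannot be oxidised), does not cleave the 1,2-diol and leaves the dithiane sulfur atoms untouched.

Step 4
Reactants: 12
Product: 14 (5S)-5-methyl-5-{[2-(9-{4-[(TBS)oxy]phenyl}nonyl)-1,3-dithian-2-yl]methyl}furan-2(5H)-one, via Z-hydroxy enoate 13 (not isolated)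
Conditions: (o-TolO)2P(O)CH2CO2Et, NaH, THF, −78 → 0 °C; then p-TsOH (cat.), CH2Cl2, rt
Reagents that add atoms: ethyl 2-[bis(2-methylphenoxy)phosphoryl]acetate CCOC(=O)CP(=O)(Oc1ccccc1C)Oc1ccccc1C
Why: Ando-type Z-selective Horner–Wadsworth–Emmons olefination gives the cis-enoate, whose tertiary hydroxyl lactonises onto the ester to form the butenolide; the aldehyde has no α-hydrogen so C4 cannot epimerise, and the still-masked ketone rules out retro-aldol cleavage under the basic conditions.

Step 5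
Reactants: 14
Product: 15 (5S)-5-methyl-5-(2-oxo-11-{4-[(TBS)oxy]phenyl}undecyl)furan-2(5H)-one
Conditions: MeI (10 equiv), CaCO3, MeCN–H2O (4:1), 45 °C
Reagents that add atoms: water O
Why: S-methylation and hydrolysis of the dithiane under near-neutral, CaCO3-buffered conditions unmasks the C6 ketone without touching the butenolide or the aryl silyl ether.

Step 6
Reactants: 15
Product: 16 (5S)-5-methyl-5-(2-methylidene-11-{4-[(TBS)oxy]phenyl}undecyl)furan-2(5H)-one
Conditions: Zn, CH2Br2, TiCl4 (premixed, THF, 0 °C); then 15, CH2Cl2, 0 °C → rt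
Reagents that add atoms: dibromomethane BrCBr
Why: Takai–Lombardo methylenation; the non-basic CH2(ZnBr)2/TiCl4 reagent methylenates the ketone selectively over the lactone and avoids the E1cB loss of the β-acyloxy group that a basic Wittig ylide would cause.

Step 7
Reactants: 16
Product: 17 (5S)-5-methyl-5-[(2R)-2-methyl-11-{4-[(TBS)oxy]phenyl}-2-[(triethylsilyl)peroxy]undecyl]furan-2(5H)-one
Conditions: Co(acac)2 (10 mol %), Et3SiH (2 equiv), O2 (1 atm), ClCH2CH2Cl, rt
Reagents that add atoms: triethylsilane CC[SiH](CC)CC; dioxygen O=O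
Why: Mukaiyama–Isayama hydroperoxysilylation (Markovnikov hydrogen-atom transfer to the electron-rich 1,1-disubstituted alkene from the hydride generated from Co(acac)2 and Et3SiH, O2 capture of the tertiary radical, silyl transfer) puts the peroxide on C6 and turns the methylene into the C6 methyl, while the hindered, electron-poor butenolide alkene should react much more slowly; the radical centre carries a methyl and an n-alkyl group, so there is no facial bias and 17 is obtained as an about 1:1 mixture with its C6 epimer, which is carried on with it.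

Step 8
Reactants: 17 (as the about 1:1 mixture with its C6 epimer from step 7)
Product: 19 plakortolide F, via hydroperoxy phenol 18 (not isolated)
Conditions: Bu4NF (2.5 equiv), THF, 0 °C; then CF3CH2OH, Et2NH (0.2 equiv), rt; SiO2 chromatography then HPLC to remove the (3S,4S,6S) epimer
Reagents that add atoms: none
Why: fluoride removes both silyl groups and the freed hydroperoxide adds 6-exo to the butenolide (intramolecular peroxy-Michael addition) on the face that carries the C5 tether, which fixes C3 as S in a cis-fused bicycle; the (6S) material cyclises in the same way to 6-epi-plakortolide F, and the two rigid bicyclic diastereomers are then separable, at the cost of about half the material.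

## Compound list

1 | (4-bromophenoxy)(tert-butyl)dimethylsilane | CC(C)(C)[Si](C)(C)Oc1ccc(Br)cc1 | starting material
2 | 1,9-dibromononane | BrCCCCCCCCCBr | starting material
3 | {4-[(TBS)oxy]phenyl}magnesium bromide | CC(C)(C)[Si](C)(C)Oc1ccc([Mg]Br)cc1 | intermediate
4 | [4-(9-bromononyl)phenoxy](tert-butyl)dimethylsilane | CC(C)(C)[Si](C)(C)Oc1ccc(CCCCCCCCCBr)cc1 | intermediate
5 | 1,3-dithiane | C1CSCSC1 | starting material
6 | (R)-2-methylglycidol, [(2R)-2-methyloxiran-2-yl]methanol | C[C@@]1(CO)CO1 | starting material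
7 | 2-lithio-1,3-dithiane | [Li]C1SCCCS1 | intermediate
8 | tert-butyl{4-[9-(1,3-dithian-2-yl)nonyl]phenoxy}dimethylsilane | CC(C)(C)[Si](C)(C)Oc1ccc(CCCCCCCCCC2SCCCS2)cc1 | intermediate
9 | 2-lithio derivative of 8 | CC(C)(C)[Si](C)(C)Oc1ccc(CCCCCCCCCC2([Li])SCCCS2)cc1 | intermediate
10 | lithium [(2R)-2-methyloxiran-2-yl]methanolate | C[C@@]1(CO[Li])CO1 | intermediate
11 | (2S)-3-[2-(9-{4-[(TBS)oxy]phenyl}nonyl)-1,3-dithian-2-yl]-2-methylpropane-1,2-diol | C[C@@](O)(CO)CC1(CCCCCCCCCc2ccc(O[Si](C)(C)C(C)(C)C)cc2)SCCCS1 | intermediate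
12 | (2S)-2-hydroxy-2-methyl-3-[2-(9-{4-[(TBS)oxy]phenyl}nonyl)-1,3-dithian-2-yl]propanal | C[C@@](O)(C=O)CC1(CCCCCCCCCc2ccc(O[Si](C)(C)C(C)(C)C)cc2)SCCCS1 | intermediate
13 | ethyl (2Z,4S)-4-hydroxy-4-methyl-5-[2-(9-{4-[(TBS)oxy]phenyl}nonyl)-1,3-dithian-2-yl]pent-2-enoate | C[C@@](O)(/C=C\C(=O)OCC)CC1(CCCCCCCCCc2ccc(O[Si](C)(C)C(C)(C)C)cc2)SCCCS1 | intermediate
14 | (5S)-5-methyl-5-{[2-(9-{4-[(TBS)oxy]phenyl}nonyl)-1,3-dithian-2-yl]methyl}furan-2(5H)-one | C[C@@]1(CC2(CCCCCCCCCc3ccc(O[Si](C)(C)C(C)(C)C)cc3)SCCCS2)OC(=O)C=C1 | intermediate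
15 | (5S)-5-methyl-5-(2-oxo-11-{4-[(TBS)oxy]phenyl}undecyl)furan-2(5H)-one | C[C@@]1(CC(=O)CCCCCCCCCc2ccc(O[Si](C)(C)C(C)(C)C)cc2)OC(=O)C=C1 | intermediate
16 | (5S)-5-methyl-5-(2-methylidene-11-{4-[(TBS)oxy]phenyl}undecyl)furan-2(5H)-one | C[C@@]1(CC(=C)CCCCCCCCCc2ccc(O[Si](C)(C)C(C)(C)C)cc2)OC(=O)C=C1 | intermediate
17 | (5S)-5-methyl-5-[(2R)-2-methyl-11-{4-[(TBS)oxy]phenyl}-2-[(triethylsilyl)peroxy]undecyl]furan-2(5H)-one | C[C@@](OO[Si](CC)(CC)CC)(CCCCCCCCCc1ccc(O[Si](C)(C)C(C)(C)C)cc1)C[C@]2(C)OC(=O)C=C2 | intermediate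
18 | (5S)-5-[(2R)-2-hydroperoxy-11-(4-hydroxyphenyl)-2-methylundecyl]-5-methylfuran-2(5H)-one | C[C@@](OO)(CCCCCCCCCc1ccc(O)cc1)C[C@]2(C)OC(=O)C=C2 | intermediate
19 | plakortolide F, (3S,4S,6R), cis-fused 1,2-dioxane/γ-lactone | C[C@@]1(CCCCCCCCCc2ccc(O)cc2)C[C@]2(C)OC(=O)C[C@@H]2OO1 | target

## Step count and risks

Total step count: 8. Longest linear sequence: 8 (from 1).

Three steps most likely to fail:

**Step 2.** The hindered tertiary dithiane anion 9 may open the alkoxide-deactivated, 2,2-disubstituted epoxide too slowly in the one-pot sequence. The fallback reverses the order of the two alkylations and masks the diol. It sets out from 5 and 6 and comes back at 11. Excess 2-lithio-1,3-dithiane 7 (small, cheap, far more reactive) opens alkoxide 10 to give (2S)-3-(1,3-dithian-2-yl)-2-methylpropane-1,2-diol F1. 2,2-Dimethoxypropane with pyridinium p-toluenesulfonate converts it into the acetonide (4S)-4-(1,3-dithian-2-ylmethyl)-2,2,4-trimethyl-1,3-dioxolane F2. n-BuLi (THF, −20 °C) gives its 2-lithio derivative F3, which is alkylated by the primary bromide 4 to the 2,2-dialkyl dithiane acetonide F4. Aqueous AcOH removes the acetonide (the aryl silyl ether survives) and returns diol 11.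

**Step 4.** The tertiary α-hydroxy aldehyde 12 may hydrate, dimerise or undergo α-ketol rearrangement, and the Z/E ratio or the lactonisation may be incomplete. The fallback sets out from 12 and comes back at 14. Ph3P=C=C=O (toluene, 80 °C) is attacked by the tertiary hydroxyl to give the acyl ylide (2S)-2-methyl-1-oxo-3-[2-(9-{4-[(TBS)oxy]phenyl}nonyl)-1,3-dithian-2-yl]propan-2-yl (triphenylphosphoranylidene)acetate F5. This closes by intramolecular Wittig reaction directly to butenolide 14, with the alkene geometry fixed by the ring.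

**Step 7.** The hydride formed from Co(acac)2 and Et3SiH may also reduce or peroxidise the butenolide alkene, in addition to the unavoidable 1:1 ratio at C6. The fallback is an ionic Markovnikov peroxymercuration, which only the electron-rich alkene undergoes. It sets out from 16 and comes back at 19. Hg(OAc)2 with anhydrous H2O2 (Et2O/CH2Cl2) gives the mercurial hydroperoxide (5S)-5-{(2R)-2-[(acetoxymercurio)methyl]-2-hydroperoxy-11-{4-[(TBS)oxy]phenyl}undecyl}-5-methylfuran-2(5H)-one F6 and its C6 epimer F7. Et2NH in CF3CH2OH closes these to the cis-fused bicyclic peroxy lactone carrying CH2HgOAc on C6 F8 and its C6 epimer F9. NaBH4 in aqueous NaOH/CH2Cl2 (0 °C, brief contact, mildly acidic work-up to re-close any opened lactone) turns CH2HgOAc into the C6 methyl, giving plakortolide F TBS ether F10 and its C6 epimer F11. Bu4NF then gives 19 and its C6 epimer, separated as in step 8.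

## Further compounds

F1 | step 2 | (2S)-3-(1,3-dithian-2-yl)-2-methylpropane-1,2-diol | C[C@@](O)(CO)CC1SCCCS1
F2 | step 2 | (4S)-4-(1,3-dithian-2-ylmethyl)-2,2,4-trimethyl-1,3-dioxolane | C[C@]1(CC2SCCCS2)COC(C)(C)O1
F3 | step 2 | 2-lithio derivative of F2 | C[C@]1(CC2([Li])SCCCS2)COC(C)(C)O1
F4 | step 2 | acetonide of 11, (4S)-4-{[2-(9-{4-[(TBS)oxy]phenyl}nonyl)-1,3-dithian-2-yl]methyl}-2,2,4-trimethyl-1,3-dioxolane | C[C@]1(CC2(CCCCCCCCCc3ccc(O[Si](C)(C)C(C)(C)C)cc3)SCCCS2)COC(C)(C)O1
F5 | step 4 | (2S)-2-methyl-1-oxo-3-[2-(9-{4-[(TBS)oxy]phenyl}nonyl)-1,3-dithian-2-yl]propan-2-yl (triphenylphosphoranylidene)acetate | C[C@@](OC(=O)C=P(c1ccccc1)(c1ccccc1)c1ccccc1)(C=O)CC1(CCCCCCCCCc2ccc(O[Si](C)(C)C(C)(C)C)cc2)SCCCS1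
F6 | step 7 | (5S)-5-{(2R)-2-[(acetoxymercurio)methyl]-2-hydroperoxy-11-{4-[(TBS)oxy]phenyl}undecyl}-5-methylfuran-2(5H)-one | CC(=O)O[Hg]C[C@@](OO)(CCCCCCCCCc1ccc(O[Si](C)(C)C(C)(C)C)cc1)C[C@]2(C)OC(=O)C=C2
F7 | step 7 | C6 epimer of F6 | CC(=O)O[Hg]C[C@](OO)(CCCCCCCCCc1ccc(O[Si](C)(C)C(C)(C)C)cc1)C[C@]2(C)OC(=O)C=C2
F8 | step 7 | cis-fused bicyclic peroxy lactone with CH2HgOAc on C6, configured as 19 | CC(=O)O[Hg]C[C@@]1(CCCCCCCCCc2ccc(O[Si](C)(C)C(C)(C)C)cc2)C[C@]2(C)OC(=O)C[C@@H]2OO1
F9 | step 7 | C6 epimer of F8 | CC(=O)O[Hg]C[C@]1(CCCCCCCCCc2ccc(O[Si](C)(C)C(C)(C)C)cc2)C[C@]2(C)OC(=O)C[C@@H]2OO1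
F10 | step 7 | plakortolide F TBS ether | C[C@@]1(CCCCCCCCCc2ccc(O[Si](C)(C)C(C)(C)C)cc2)C[C@]2(C)OC(=O)C[C@@H]2OO1
F11 | step 7 | 6-epi-plakortolide F TBS ether | C[C@]1(CCCCCCCCCc2ccc(O[Si](C)(C)C(C)(C)C)cc2)C[C@]2(C)OC(=O)C[C@@H]2OO1
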